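The data come from a simulation from invented constants; noise was put on by code.

At 30 °C the alder run stopped early: from 4.00 h to 72.0 h its target stayed near 56%, with 42% of the substrate still there. At −5 °C, the oak run crept on to 99% at 360 h.

in all of them: substrate 0.80 M; free catalyst 40 mM
- oak: partner 1.3 M; temperature −5 °C; run made earlier
- alder: partner 3 M; temperature 30 °C; run made earlier
- ochre: partner 2.00 M; temperature 60 °C; time 20 h
- green: partner 2.00 M; at 0 °C until 4.0 h, from then on at 60 °C; time 20 h
- grey: partner 2.00 M; temperature 0 °C; time 20 h
- blue: partner 2.00 M; temperature 30 °C; time 20 h

| run | time / h | target / % | substrate / % |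
|---|---|---|---|
| oak | 30.0 | 63 | 33 |
| oak | 50.0 | 79 | 22 |
| oak | 72.0 | 86 | 12 |
| oak | 120 | 93 | 7 |
| oak | 144 | 95 | 5 |
| oak | 240 | 97 | 1 |
| oak | 360 | 99 | 2 |
| alder | 4.00 | 55 | 42 |
| alder | 12.0 | 56 | 42 |
| alder | 20.0 | 57 | 43 |
| alder | 25.0 | 56 | 42 |
| alder | 40.0 | 57 | 44 |
| alder | 48.0 | 58 | 42 |
| alder | 72.0 | 56 | 42 |

(standard deviation of a reading: 1.5 percentage points)



* which flask leads in amount of target, in percent of the substrate charged ("all alike" within 1.5 percentage points) (ochre / green / grey / blue / all alike)
* how much target is there at the end, in percent of the substrate charged: ochre
* how much target is there at the end, in percent of the substrate charged: green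
* how much target is there at the end, in percent of the substrate charged: grey
* how much target is there at the end, in percent of the substrate charged: blue

Blue looks nearly the same as alder, with the same temperature, substrate and free catalyst. But it holds 2.50 equivalents of partner per substrate charged, fewer than alder's 3.75. A flat line with substrate left can be read in two ways: a balance of forward and back reaction, or a partner lost to a side path, after which nothing moves. The partner was never read, so the runs could not separate these. I reckoned with the second, which is kinetic against thermodynamic control.

I followed one partner molecule to its fork: it either meets substrate and gives target, or takes the side path. Its chance of target goes with the substrate left, so long as that chance stays small, and in alder 14.9% of the partner charge ended as target. At a fixed temperature and catalyst charge, each equivalent of partner then removes the same share of the substrate left. So I defined the reach as the natural logarithm of substrate charged over substrate left, per equivalent of partner charged, and alder's last reading gave 0.231. Carried to blue's smaller charge, the reach gave me 43.9% target. For green, it meant that target made in the cold hours would stay after heating, on top of what the hot stage added.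

The forecast put blue at 46%, ochre at 3.5%, green at 3.5% and grey at 80%, with grey leading. It took alder's plateau as a level “which reads as equilibrium rather than a stall”. On blue we stood close, but on green we differed, since the forecast returned green to ochre's level and I did not.

    substrate + free catalyst ⇌ catalyst intermediate A (K = 0.520 M⁻¹, k = 11.0 M⁻¹ h⁻¹, Ea = 51.0 kJ mol⁻¹, ΔH = −31.0 kJ mol⁻¹)
    partner + catalyst intermediate A ⇌ catalyst intermediate B (K = 0.850 M⁻¹, k = 4.30 M⁻¹ h⁻¹, Ea = 73.0 kJ mol⁻¹, ΔH = −51.0 kJ mol⁻¹)
    catalyst intermediate B → free catalyst + target (k = 89.0 h⁻¹, Ea = 75.0 kJ mol⁻¹)
    partner → decomposed reagent (k = 0.0130 h⁻¹, Ea = 98.0 kJ mol⁻¹)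
    (constants at 0 °C)

The flask in the lead was grey, with 78.8% of target, and green ended at 32.1%. At the change, at 4.00 h, green's partner stood at 83.4% of its charge and its target at 29.6%; at 10.0 h its partner stood at 0% and its target at 32.1%. Blue ended at 43.3% against the 43.9% from alder's reach of 0.231, with its partner, the limiting reagent there, at 0%. Ochre's end at 3.90% gives a reach of 0.0159, far below alder's. Applied to the partner and the 69.5% of substrate that green held at the change, that reach gives 32.8% target, and green held 32.1%.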